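**Retrosynthetic overview** (atom numbers are labdane numbers)
1. End game: free C15–OH, C3 acetate and C18 tiglate come from diol 21, made from enone 18 by C3 reduction and reductive hydroxymethylation, which sets trans C5–H and quaternary C4.
2. Enone 18 comes from enal 14 by reductive 1,3-transposition: the exocyclic C8=C17 next to C7H2 is a masked C7=C8–C17H=O enal.
3. Ring B of 14 is cut at C9–C10 and C5–C6: Diels–Alder reaction of the cyclic 1-amino-3-siloxy diene 4 (ring A, C3=C4–C5=C10) with the 2-vinyl enal 11 (C6=C7–C8(CHO)=C9–chain), then [3,3] shift of the 1,5-diene C6=C7–C8–C3–C4=C5 in the bicyclo[2.2.2]octene.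
4. Enabling feature: the oxygen on C3 of ring A is 1,3 to C5 and para to C10, so C3 and C5 can carry the N and O donors of the diene; the C3–C8 bond that must break is flanked by the amino group (C3) and the formyl group (C8).
5. Ring order: ring A is present from 2-methylcyclohexane-1,3-dione (steps 1–3), chain 11 comes from geraniol (steps 4–9), ring B is formed in step 10.

Key step: step 10

Remarks on the chemistry: 3-bromo-2,4-dimethylphenol, used only in the fallback to step 10, is assumed to be a catalogue compound. Which enantiomer of the diol catalyst in step 10 leads to the (9S,10S) series of 14 is to be fixed in a pilot run.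

**Step 1**
Reactants: 1 2-methylcyclohexane-1,3-dione
Product: 2 3-(dimethylamino)-2-methylcyclohex-2-en-1-one
Conditions: Me2NH (2 M in THF), AcOH (cat.), PhMe, 4 Å MS, 80 °C
Reagents that add atoms: dimethylamine, CNC
Why: Condensation of a 1,3-dione with a secondary amine should give the vinylogous amide (enaminone formation); no stereocentre is formed.

**Step 2**
Reactants: 2 3-(dimethylamino)-2-methylcyclohex-2-en-1-one
Product: 3 3-(dimethylamino)-2,6-dimethylcyclohex-2-en-1-one
Conditions: LDA, THF, −78 °C; MeI, −78 → 0 °C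
Reagents that add atoms: iodomethane, CI
Why: Kinetic deprotonation of a vinylogous amide occurs at the alpha-prime carbon (C10) and the enolate is C-methylated (enolate alkylation); the new centre is racemic and is made trigonal again in step 3.

**Step 3**
Reactants: 3 3-(dimethylamino)-2,6-dimethylcyclohex-2-en-1-one
Product: 4 3-[(tert-butyldimethylsilyl)oxy]-N,N,2,4-tetramethylcyclohexa-1,3-dien-1-amine
Conditions: KHMDS, THF, −78 °C; TBSCl, −78 → 23 °C
Reagents that add atoms: tert-butyldimethylsilyl chloride, CC(C)(C)[Si](C)(C)Cl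
Why: The base removes the only alpha-prime hydrogen (C10–H) and O-silylation of the enolate should give the 1-amino-3-siloxy diene (silyl enol ether formation) with the diene termini at C3 and C10.

**Step 4**
Reactants: 5 geraniol
Product: 6 geranyl triisopropylsilyl ether
Conditions: TIPSCl, imidazole, DMF, 23 °C
Reagents that add atoms: triisopropylsilyl chloride, CC(C)[Si](Cl)(C(C)C)C(C)C
Why: Silylation of the primary allylic alcohol gives an ether that should survive acid, dissolving metal and hydride in the later steps.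

**Step 5**
Reactants: 6 geranyl triisopropylsilyl ether
Product: 7 6,7-epoxygeranyl triisopropylsilyl ether
Conditions: mCPBA (1.0 equiv), NaHCO3, CH2Cl2, 0 °C
Reagents that add atoms: 3-chloroperbenzoic acid, O=C(OO)c1cccc(Cl)c1
Why: Peracid epoxidation (Prilezhaev reaction) should select the remote, more electron-rich trisubstituted alkene over the one next to the allylic oxygen; the epoxide centre is racemic and is destroyed in step 6.

**Step 6**
Reactants: 7 6,7-epoxygeranyl triisopropylsilyl ether
Product: 8 (4E)-4-methyl-6-[(triisopropylsilyl)oxy]hex-4-enal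
Conditions: H5IO6, THF/Et2O, 0 °C
Reagents that add atoms: none
Why: Periodic acid opens the epoxide to the glycol and cleaves it (Malaprade cleavage) to the aldehyde, which will become C9.

**Step 7**
Reactants: 8 (4E)-4-methyl-6-[(triisopropylsilyl)oxy]hex-4-enal
Product: 9 (2E,6E)-6-methyl-8-[(triisopropylsilyl)oxy]octa-2,6-dienal
Conditions: Ph3P=CHCHO (1.1 equiv), PhMe, 80 °C
Reagents that add atoms: (triphenylphosphoranylidene)acetaldehyde, O=CC=P(c1ccccc1)(c1ccccc1)c1ccccc1
Why: Wittig olefination with the stabilised formyl ylide should give the (E)-enal.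

**Step 8**
Reactants: 9 (2E,6E)-6-methyl-8-[(triisopropylsilyl)oxy]octa-2,6-dienal
Product: 10 (2Z,6E)-2-iodo-6-methyl-8-[(triisopropylsilyl)oxy]octa-2,6-dienal
Conditions: I2, DMAP (cat.), K2CO3, THF/H2O, 23 °C
Reagents that add atoms: iodine, I-I
Why: Amine-catalysed alpha-iodination of an enal (conjugate addition of DMAP, iodination, elimination) should give the (Z)-2-iodo enal and leave the isolated alkene untouched.

**Step 9**
Reactants: 10 (2Z,6E)-2-iodo-6-methyl-8-[(triisopropylsilyl)oxy]octa-2,6-dienal
Product: 11 (2E,6E)-2-ethenyl-6-methyl-8-[(triisopropylsilyl)oxy]octa-2,6-dienal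
Conditions: Bu3SnCH=CH2, Pd2(dba)3 (cat.), AsPh3, CuI (cat.), DMF, 23 °C; used at once
Reagents that add atoms: tributyl(vinyl)stannane, C=C[Sn](CCCC)(CCCC)CCCC
Why: Stille coupling of an alpha-iodo enal proceeds with retention, so the vinyl group (C7=C6) ends cis to the C9 chain and the formyl group trans to it.

**Step 10**
Reactants: 4 amino siloxy diene (1.5 equiv); 11 2-vinyl enal
Product: 14 (9S,10S) enone enal, via bicyclo[2.2.2]octene cycloadduct 12 (not isolated), via silyloxy enamine 13 (not isolated)
Conditions: trans-2,2-dimethyl-α,α,α′,α′-tetra(naphth-1-yl)-1,3-dioxolane-4,5-dimethanol (20 mol %, antipode chosen for the 9S,10S configuration of 14), PhMe, −40 → 23 °C, then 60 °C; then 1 M HCl, THF, 0 → 23 °C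
Reagents that add atoms: water, O
Why: The diol hydrogen-bonds to the formyl group of 11 and diene 4 adds across C8=C9 in a normal-demand Diels–Alder reaction (terminus C10 to the beta carbon C9, amino-bearing C3 to C8) to give 12, a 1,5-diene (C6=C7–C8–C3–C4=C5) whose C3–C8 bond, weakened by the amino donor on C3 and the formyl acceptor on C8, migrates on warming by a Cope [3,3] shift (concerted, or stepwise by retro-Mannich cleavage and vinylogous re-addition) to make C5–C6 and give 13; acid then hydrolyses the enamine to the C3 ketone and eliminates the C5 silyloxy group to the C4=C5 enone. The closest known reaction types are the hydrogen-bond-catalysed Diels–Alder reaction of 1-amino-3-siloxy dienes with alpha-substituted enals and the Cope rearrangement of endo-5-vinylbicyclo[2.2.2]oct-2-enes to cis-fused hexahydronaphthalenes. Ring B is closed first across C3 and C10 by the [4+2] cycloaddition and is then recast by the six-centre [3,3] shift, so that overall the C6–C9 diene of 11 has added across C5=C10 of ring A. C9 and C10 are set in the cycloaddition: the exo-formyl transition state keeps the formyl group toward the C1–C2 bridge and the vinyl group and the C9 chain (cis to each other in the (E)-enal) toward the C4=C5 bridge, which places the chain cis to the C10 methyl, and the face of the enal is chosen by the chiral diol; C5 is stereogenic only in 13 and becomes trigonal in 14. The step needs C=C over C=O periselectivity, C10-to-C9 regiochemistry and exo selectivity, which the alpha substituent of the enal, the push of both donors toward C10 and the steric demand of the ethano bridge should secure.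

**Step 11**
Reactants: 14 (9S,10S) enone enal
Product: 15 (9S,10S) enone allylic alcohol
Conditions: NaBH4, MeOH/CH2Cl2, −78 °C
Reagents that add atoms: none
Why: At low temperature borohydride should reduce the aldehyde 1,2 much faster than the hindered, tetrasubstituted enone (chemoselective carbonyl reduction).

**Step 12**
Reactants: 15 (9S,10S) enone allylic alcohol
Product: 18 (9R,10S) exocyclic-methylene enone, via N-allyl sulfonylhydrazide 16 (not isolated), via allylic diazene 17 (not isolated)
Conditions: PPh3, DEAD, 2-nitrobenzenesulfonylhydrazide, THF, −30 → 23 °C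
Reagents that add atoms: none
Why: Mitsunobu displacement by the sulfonylhydrazide, loss of sulfinic acid and retro-ene loss of N2 from the allylic diazene deliver hydrogen to C7 and move the double bond to C8=C17 (reductive allylic transposition); no stereocentre is formed because C7 becomes CH2.

**Step 13**
Reactants: 18 (9R,10S) exocyclic-methylene enone
Product: 20 (4S,5S,9R,10S) hydroxymethyl ketone, via lithium enolate 19 (not isolated)
Conditions: Li (2.2 equiv), NH3(l)/THF, t-BuOH (1.0 equiv), −78 °C; NH3 removed; CH2O (gas), THF, −78 → −40 °C; NH4Cl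
Reagents that add atoms: formaldehyde, C=O
Why: Dissolving-metal (Birch-type) reduction of the enone protonates C5 axially to give the trans ring fusion (H5 anti to the C10 methyl), and the regiodefined C4 enolate should add formaldehyde (aldol) from the face opposite the C10 methyl, leaving CH2OH equatorial and the C4 methyl axial.

**Step 14**
Reactants: 20 (4S,5S,9R,10S) hydroxymethyl ketone
Product: 21 (3R,4S,5S,9R,10S) 3,18-diol
Conditions: NaBH4, MeOH, 0 °C
Reagents that add atoms: none
Why: Hydride should attack the C3 ketone axially, away from the axial C4 methyl, giving the equatorial alcohol cis to the C10 methyl (substrate-controlled ketone reduction).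

**Step 15**
Reactants: 21 (3R,4S,5S,9R,10S) 3,18-diol
Product: 22 18-O-tiglate
Conditions: tigloyl chloride (1.1 equiv), pyridine, DMAP (cat.), CH2Cl2, −20 → 0 °C
Reagents that add atoms: (E)-2-methylbut-2-enoyl chloride, C/C=C(\C)C(=O)Cl
Why: Acylation should discriminate the primary C18 alcohol from the hindered secondary C3 alcohol next to the quaternary carbon (DMAP-catalysed esterification).

**Step 16**
Reactants: 22 18-O-tiglate
Product: 23 3-O-acetyl 18-O-tiglate
Conditions: Ac2O, pyridine, DMAP (cat.), CH2Cl2, 23 °C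
Reagents that add atoms: acetic anhydride, CC(=O)OC(C)=O
Why: Acetylation of the remaining secondary alcohol retains the configuration at C3.

**Step 17**
Reactants: 23 3-O-acetyl 18-O-tiglate
Product: 24 target
Conditions: HF·pyridine, pyridine, THF, 0 → 23 °C
Reagents that add atoms: none
Why: Fluoride-driven cleavage of the silyl ether frees the C15 allylic alcohol and should leave both esters and the exocyclic alkene intact.

**Compound list**
1 | 2-methylcyclohexane-1,3-dione | CC1C(=O)CCCC1=O | starting material
2 | 3-(dimethylamino)-2-methylcyclohex-2-en-1-one | CN(C)C1=C(C)C(=O)CCC1 | intermediate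
3 | 3-(dimethylamino)-2,6-dimethylcyclohex-2-en-1-one (racemic) | CN(C)C1=C(C)C(=O)C(C)CC1 | intermediate
4 | 3-[(tert-butyldimethylsilyl)oxy]-N,N,2,4-tetramethylcyclohexa-1,3-dien-1-amine | CN(C)C1=C(C)C(O[Si](C)(C)C(C)(C)C)=C(C)CC1 | intermediate
5 | geraniol, (2E)-3,7-dimethylocta-2,6-dien-1-ol | CC(C)=CCC/C(C)=C/CO | starting material
6 | geranyl triisopropylsilyl ether | CC(C)=CCC/C(C)=C/CO[Si](C(C)C)(C(C)C)C(C)C | intermediate
7 | 6,7-epoxygeranyl triisopropylsilyl ether (racemic epoxide) | CC1(C)OC1CC/C(C)=C/CO[Si](C(C)C)(C(C)C)C(C)C | intermediate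
8 | (4E)-4-methyl-6-[(triisopropylsilyl)oxy]hex-4-enal | O=CCC/C(C)=C/CO[Si](C(C)C)(C(C)C)C(C)C | intermediate
9 | (2E,6E)-6-methyl-8-[(triisopropylsilyl)oxy]octa-2,6-dienal | O=C/C=C/CC/C(C)=C/CO[Si](C(C)C)(C(C)C)C(C)C | intermediate
10 | (2Z,6E)-2-iodo-6-methyl-8-[(triisopropylsilyl)oxy]octa-2,6-dienal | O=C/C(I)=C/CC/C(C)=C/CO[Si](C(C)C)(C(C)C)C(C)C | intermediate
11 | (2E,6E)-2-ethenyl-6-methyl-8-[(triisopropylsilyl)oxy]octa-2,6-dienal | O=C/C(C=C)=C/CC/C(C)=C/CO[Si](C(C)C)(C(C)C)C(C)C | intermediate
12 | Diels–Alder adduct: 1-(dimethylamino)-2-ethenyl-4,6-dimethyl-5-[(tert-butyldimethylsilyl)oxy]-3-[(3E)-3-methyl-5-(triisopropylsilyloxy)pent-3-enyl]bicyclo[2.2.2]oct-5-ene-2-carbaldehyde; formyl anti, vinyl and side chain syn to the C5=C6 bridge | CN(C)[C@]12CC[C@](C)(C(O[Si](C)(C)C(C)(C)C)=C1C)[C@H](CC/C(C)=C/CO[Si](C(C)C)(C(C)C)C(C)C)[C@]2(C=O)C=C | intermediate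
13 | cis-fused 4a-[(tert-butyldimethylsilyl)oxy]-6-(dimethylamino)-5,8a-dimethyl-1-[(3E)-3-methyl-5-(triisopropylsilyloxy)pent-3-enyl]-1,4,4a,7,8,8a-hexahydronaphthalene-2-carbaldehyde; side chain and silyloxy group cis to the 8a-methyl | O=CC1=CC[C@]2(O[Si](C)(C)C(C)(C)C)[C@@](C)(CCC(N(C)C)=C2C)[C@@H]1CC/C(C)=C/CO[Si](C(C)C)(C(C)C)C(C)C | intermediate
14 | (1S,8aS)-5,8a-dimethyl-1-[(3E)-3-methyl-5-(triisopropylsilyloxy)pent-3-enyl]-6-oxo-1,4,6,7,8,8a-hexahydronaphthalene-2-carbaldehyde (labdane numbering 9S,10S; chain cis to the angular methyl) | O=CC1=CCC2=C(C)C(=O)CC[C@@]2(C)[C@@H]1CC/C(C)=C/CO[Si](C(C)C)(C(C)C)C(C)C | intermediate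
15 | allylic alcohol from 14 (CHO reduced to CH2OH; 9S,10S) | OCC1=CCC2=C(C)C(=O)CC[C@@]2(C)[C@@H]1CC/C(C)=C/CO[Si](C(C)C)(C(C)C)C(C)C | intermediate
16 | N-allyl-N-(2-nitrobenzenesulfonyl)hydrazine from 15 (OH replaced by N(NH2)SO2Ar) | NN(CC1=CCC2=C(C)C(=O)CC[C@@]2(C)[C@@H]1CC/C(C)=C/CO[Si](C(C)C)(C(C)C)C(C)C)S(=O)(=O)c1ccccc1[N+](=O)[O-] | intermediate
17 | allylic diazene from 16 (CH2–N=NH on C8) | N=NCC1=CCC2=C(C)C(=O)CC[C@@]2(C)[C@@H]1CC/C(C)=C/CO[Si](C(C)C)(C(C)C)C(C)C | intermediate
18 | (9R,10S) 4,10-dimethyl-8(17)-methylidene Δ4-3-ketone with the C9 chain cis to the C10 methyl: (4aS,5R)-1,4a-dimethyl-6-methylidene-5-[(3E)-3-methyl-5-(triisopropylsilyloxy)pent-3-enyl]-4,4a,5,6,7,8-hexahydronaphthalen-2(3H)-one | C=C1CCC2=C(C)C(=O)CC[C@@]2(C)[C@@H]1CC/C(C)=C/CO[Si](C(C)C)(C(C)C)C(C)C | intermediate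
19 | lithium C3–C4 enolate of the trans-fused ketone (H5 trans to the C10 methyl) | C=C1CC[C@@H]2C(C)=C([O-])CC[C@@]2(C)[C@@H]1CC/C(C)=C/CO[Si](C(C)C)(C(C)C)C(C)C.[Li+] | intermediate
20 | (4S,5S,9R,10S) trans-fused 3-ketone with equatorial C18 hydroxymethyl and axial C4 methyl | C=C1CC[C@@H]2[C@@](C)(CO)C(=O)CC[C@@]2(C)[C@@H]1CC/C(C)=C/CO[Si](C(C)C)(C(C)C)C(C)C | intermediate
21 | (3R,4S,5S,9R,10S) 3,18-diol, equatorial 3-OH cis to the C10 methyl, 15-O-triisopropylsilyl | C=C1CC[C@@H]2[C@@](C)(CO)[C@H](O)CC[C@@]2(C)[C@@H]1CC/C(C)=C/CO[Si](C(C)C)(C(C)C)C(C)C | intermediate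
22 | 18-O-tiglate of 21 | C=C1CC[C@@H]2[C@@](C)(COC(=O)/C(C)=C/C)[C@H](O)CC[C@@]2(C)[C@@H]1CC/C(C)=C/CO[Si](C(C)C)(C(C)C)C(C)C | intermediate
23 | 3-O-acetyl-18-O-tiglate, 15-O-triisopropylsilyl | C=C1CC[C@@H]2[C@@](C)(COC(=O)/C(C)=C/C)[C@H](OC(C)=O)CC[C@@]2(C)[C@@H]1CC/C(C)=C/CO[Si](C(C)C)(C(C)C)C(C)C | intermediate
24 | target, (3R,4S,5S,9R,10S)-3-acetoxy-15-hydroxylabda-8(17),13E-dien-18-yl (2E)-2-methylbut-2-enoate | C=C1CC[C@@H]2[C@@](C)(COC(=O)/C(C)=C/C)[C@H](OC(C)=O)CC[C@@]2(C)[C@@H]1CC/C(C)=C/CO | target

**Totals**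
Total step count: 17. Longest linear sequence: 14 steps (steps 4–17, from geraniol).

**Steps most likely to fail**

Step 10. The cycloaddition may stall at the congested C9–C10 bond, the diene may add to the formyl C=O instead of the C=C bond, the exo and facial selectivities may be low, or the [3,3] shift may not follow. The fallback closes ring B on an aromatic ring A in separate, known steps; it sets out from aldehyde 8 and comes back at enone 18. Aldehyde 8 with indium and 1,4-dibromobut-2-yne in THF/H2O should give the dienyl carbinol (7E)-7-methyl-3-methylidene-9-[(triisopropylsilyl)oxy]nona-1,7-dien-4-ol F1. Hydroboration of its vinyl group with 9-BBN and Suzuki–Miyaura coupling with 3-bromo-2,4-dimethylphenol (PdCl2(dppf), K3PO4, THF/H2O) should make the C5–C6 bond and give 3-[(7E)-4-hydroxy-7-methyl-3-methylidene-9-[(triisopropylsilyl)oxy]non-7-en-1-yl]-2,4-dimethylphenol F2. Methyl chloroformate and pyridine should convert both hydroxyls into the bis(methyl carbonate) F3. Pd2(dba)3 with a chiral bisphosphine and K2CO3 in MeOH/THF should free the phenoxide and close ring B by intramolecular dearomative Tsuji–Trost alkylation at the para carbon (C9–C10, exocyclic C8=C17), giving the cross-conjugated dienone F4, the 1,2-didehydro derivative of 18. Li/NH3 (2 equiv, then NH4Cl) should reduce the less substituted C1=C2 enone bond and return to 18.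

Step 13. Proton transfer between enolate and product, O-alkylation or double addition of formaldehyde, low facial selectivity at C4 or reductive loss of the allylic silyl ether may occur. The fallback separates reduction and C–C bond formation; it sets out from 18 and comes back at 20. Li/NH3 reduction followed by Me3SiCl/Et3N should give the trans-fused trimethylsilyl enol ether F5, which is isolated. Mukaiyama aldol hydroxymethylation with aqueous formaldehyde and Yb(OTf)3 in THF should then give 20.

Step 12. The sulfonylhydrazide may condense with the ketone, or the allylic diazene may lose N2 without clean hydrogen transfer. The fallback uses a palladium hydride instead of a diazene; it sets out from 15 and comes back at 18. Formic acetic anhydride and pyridine should give the allylic formate F6. Pd(OAc)2/PBu3 in dioxane should ionise it, the allylpalladium formate losing CO2 and delivering hydride to the ring terminus C7 to give 18.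

**Further compounds**
F1 | step 10 | (7E)-7-methyl-3-methylidene-9-[(triisopropylsilyl)oxy]nona-1,7-dien-4-ol (racemic) | C=CC(=C)C(O)CC/C(C)=C/CO[Si](C(C)C)(C(C)C)C(C)C
F2 | step 10 | 3-[(7E)-4-hydroxy-7-methyl-3-methylidene-9-[(triisopropylsilyl)oxy]non-7-en-1-yl]-2,4-dimethylphenol (racemic) | Cc1ccc(O)c(C)c1CCC(=C)C(O)CC/C(C)=C/CO[Si](C(C)C)(C(C)C)C(C)C
F3 | step 10 | bis(methyl carbonate) of F2 (racemic) | COC(=O)Oc1ccc(C)c(CCC(=C)C(OC(=O)OC)CC/C(C)=C/CO[Si](C(C)C)(C(C)C)C(C)C)c1C
F4 | step 10 | 1,2-didehydro derivative of 18 (cross-conjugated 1,4-dien-3-one, C9 and C10 as in 18) | C=C1CCC2=C(C)C(=O)C=C[C@@]2(C)[C@@H]1CC/C(C)=C/CO[Si](C(C)C)(C(C)C)C(C)C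
F5 | step 13 | trimethylsilyl enol ether (C3–C4) of the trans-fused ketone from 18 | C=C1CC[C@@H]2C(C)=C(O[Si](C)(C)C)CC[C@@]2(C)[C@@H]1CC/C(C)=C/CO[Si](C(C)C)(C(C)C)C(C)C
F6 | step 12 | formate ester of allylic alcohol 15 | O=COCC1=CCC2=C(C)C(=O)CC[C@@]2(C)[C@@H]1CC/C(C)=C/CO[Si](C(C)C)(C(C)C)C(C)C
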